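**Retrosynthetic overview**
- Target 18 is reached from its bis-MOM ether 17 by acid. 17 is cut at the C2–C1′ bond between ring C and the 4-methoxyphenyl ring, giving chromone 15 and 4-methoxyphenylboronic acid 16 (asymmetric conjugate arylation).
- The strategy rests on the single stereocentre C2 of ring C. It is benzylic and β to the C4 carbonyl, so it maps onto the β-carbon of a chromone enone whose hexasubstituted ring A (5-OH, 6-Me, 7-OH, 8-prenyl) is already fixed.
- 15 comes from the 5-O-prenyl ether 11 by a Claisen–Cope relay of the prenyl group from O5 via the methyl-blocked C6 to C8. 11 comes from 5,7-dihydroxy-6-methylchromone 8.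
- 8 comes from chromone 7, made by Friedel–Crafts closure of the symmetric aryloxyacrylic acid 6. 6 comes from phenol 3 and ethyl propiolate 4, and 3 from 2,6-dimethoxytoluene 1 by C–H borylation and oxidation.
- Ring order: ring A is bought, ring C is closed onto it, and ring B is attached last at C2.

Key step: step 11

Assumption: the (S)-antipode of the bisphosphine is written for the 2S product, by analogy with the facial sense of atropisomeric bisphosphine–rhodium catalysts on cyclic enones; the sense is to be confirmed on the first run and the (R)-antipode used instead if needed.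

**Route**

Step 1
Reactants: 1 2,6-dimethoxytoluene
Product: 2 2-(3,5-dimethoxy-4-methylphenyl)-4,4,5,5-tetramethyl-1,3,2-dioxaborolane
Conditions: [Ir(OMe)(cod)]2 (1.5 mol%), 4,4′-di-tert-butyl-2,2′-bipyridine (3 mol%), B2pin2 (1.0 equiv), THF, 80 °C
Reagents that add atoms: bis(pinacolato)diboron, CC1(C)OB(OC1(C)C)B1OC(C)(C)C(C)(C)O1
Why: Iridium-catalysed aromatic C–H borylation is sterically governed, and the C–H para to the methyl group is the only ring position without an ortho substituent, so the boron should enter there.

Step 2
Reactants: 2 2-(3,5-dimethoxy-4-methylphenyl)-4,4,5,5-tetramethyl-1,3,2-dioxaborolane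
Product: 3 3,5-dimethoxy-4-methylphenol
Conditions: KHSO5 (used as the triple salt 2KHSO5·KHSO4·K2SO4, 1.1 equiv), acetone/H2O, 0 °C → rt
Reagents that add atoms: potassium peroxymonosulfate, [K+].[O-]S(=O)(=O)OO
Why: Oxidation of an arylboronate by a peroxide proceeds by 1,2-migration of the aryl group from boron to oxygen and hydrolysis of the borate, which gives the phenol at the former C–B carbon.

Step 3
Reactants: 3 3,5-dimethoxy-4-methylphenol; 4 ethyl propiolate
Product: 5 ethyl (E)-3-(3,5-dimethoxy-4-methylphenoxy)acrylate
Conditions: DABCO (10 mol%), CH2Cl2, 0 °C → rt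
Reagents that add atoms: none
Why: Amine-catalysed oxa-Michael addition of a phenol to a terminal ynoate should give the β-aryloxyacrylate, with the E isomer favoured.

Step 4
Reactants: 5 ethyl (E)-3-(3,5-dimethoxy-4-methylphenoxy)acrylate
Product: 6 (E)-3-(3,5-dimethoxy-4-methylphenoxy)acrylic acid
Conditions: LiOH·H2O (3 equiv), THF/H2O (3:1), rt; then 1 M HCl to pH 2
Reagents that add atoms: lithium hydroxide, [Li+].[OH-]
Why: Ester saponification at room temperature should be faster than addition–elimination at the β-carbon of the vinylogous carbonate, so the aryl vinyl ether is kept.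

Step 5
Reactants: 6 (E)-3-(3,5-dimethoxy-4-methylphenoxy)acrylic acid
Product: 7 5,7-dimethoxy-6-methylchromone
Conditions: P2O5 in MeSO3H (1:10 w/w), rt → 50 °C; poured onto ice
Reagents that add atoms: none
Why: Intramolecular Friedel–Crafts acylation closes ring C (C4–C4a bond) onto either of the two equivalent ortho carbons, each activated by an ortho and a para oxygen; reversible protonation of the enol ether in the strong acid lets the E acid reach the cis geometry needed for closure.

Step 6
Reactants: 7 5,7-dimethoxy-6-methylchromone
Product: 8 5,7-dihydroxy-6-methylchromone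
Conditions: BBr3 (5 equiv), CH2Cl2, −78 °C → rt; MeOH, then H2O
Reagents that add atoms: none
Why: Lewis-acid cleavage of aryl methyl ethers by BBr3 removes both methyl groups, the peri 5-OMe first through chelation to the C4 carbonyl, and the chromone ring is stable to the reagent.

Step 7
Reactants: 8 5,7-dihydroxy-6-methylchromone
Product: 9 5-hydroxy-7-(methoxymethoxy)-6-methylchromone
Conditions: MOMCl (1.1 equiv), i-Pr2NEt (1.5 equiv), CH2Cl2, 0 °C → rt
Reagents that add atoms: chloromethyl methyl ether, COCCl
Why: O-Alkylation with an amine base should take the more acidic, unchelated 7-OH and leave the 5-OH, which is held in a hydrogen bond to the C4 carbonyl.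

Step 8
Reactants: 9 5-hydroxy-7-(methoxymethoxy)-6-methylchromone; 10 prenyl bromide
Product: 11 7-(methoxymethoxy)-6-methyl-5-(prenyloxy)chromone
Conditions: K2CO3 (3 equiv), acetone, reflux
Reagents that add atoms: none
Why: Williamson etherification of the only remaining phenol with the reactive allylic bromide should proceed once carbonate in hot acetone breaks the chelate.

Step 9
Reactants: 11 7-(methoxymethoxy)-6-methyl-5-(prenyloxy)chromone
Product: 14 5-hydroxy-7-(methoxymethoxy)-6-methyl-8-prenylchromone, via C6 ortho-dienone 12 (not isolated), via C8 para-dienone 13 (not isolated)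
Conditions: Eu(fod)3 (fod = 6,6,7,7,8,8,8-heptafluoro-2,2-dimethyloctane-3,5-dionate; 10 mol%), NaHCO3, PhCl, 85 °C
Reagents that add atoms: none
Why: In this aromatic para-Claisen rearrangement the first [3,3] shift puts a reverse-prenyl group on C6, which cannot enolise because it carries the methyl group, so a Cope [3,3] shift carries the chain on to C8 with its normal terminus and tautomerisation restores the chelated phenol; the MOM group on O7 prevents cyclisation onto the new ortho chain.

Step 10
Reactants: 14 5-hydroxy-7-(methoxymethoxy)-6-methyl-8-prenylchromone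
Product: 15 5,7-bis(methoxymethoxy)-6-methyl-8-prenylchromone
Conditions: NaH (1.5 equiv), DMF, 0 °C; then MOMCl (1.5 equiv), 0 °C → rt
Reagents that add atoms: chloromethyl methyl ether, COCCl
Why: Irreversible deprotonation with the non-nucleophilic hydride frees the chelated, hindered 5-phenoxide for O-alkylation without attack on C2 of the chromone.

Step 11
Reactants: 15 5,7-bis(methoxymethoxy)-6-methyl-8-prenylchromone; 16 4-methoxyphenylboronic acid (3 equiv)
Product: 17 (2S)-5,7-bis(methoxymethoxy)-4′-methoxy-6-methyl-8-prenylflavanone
Conditions: [Rh(OH)(cod)]2 (3 mol%), (S)-MeO-F12-BIPHEP [(S)-6,6′-dimethoxy-2,2′-bis{bis(3,4,5-trifluorophenyl)phosphino}-1,1′-biphenyl, 6.6 mol%], CH2Cl2/H2O (10:1), 20–30 °C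
Reagents that add atoms: none
Why: The aryl group passes from boron to the hydroxorhodium complex, the aryl–rhodium bond adds across C2=C3 with the aryl on C2, and water protonates the resulting oxa-π-allyl rhodium enolate at C3 and regenerates the Rh–OH species. The closest known reaction type is the rhodium-catalysed asymmetric 1,4-addition of arylboronic acids to chromones (Hayashi–Miyaura-type conjugate addition). No ring is closed: ring C is already present and its O1–C2 bond stays intact, so no chalcone can form and scramble C2. The C2 stereocentre is set by the atropisomeric bisphosphine alone, which must deliver the aryl group to the Re face of C2 (priorities O1 > C3 > H) of the flat, achiral chromone to give 2S. The step needs enantioface selectivity, 1,4- over 1,2-addition and alkene chemoselectivity: the electron-poor ligand and the low temperature should keep the catalyst from adding to the product ketone, which is also shielded by the peri 5-OMOM group, and the trisubstituted, unactivated prenyl alkene should not insert into the aryl–rhodium bond.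

Step 12
Reactants: 17 (2S)-5,7-bis(methoxymethoxy)-4′-methoxy-6-methyl-8-prenylflavanone
Product: 18 (2S)-5,7-dihydroxy-4′-methoxy-6-methyl-8-prenylflavanone (target)
Conditions: 3 M aq HCl/MeOH (1:5), 45 °C; NaHCO3 quench at full conversion
Reagents that add atoms: none
Why: Acid-catalysed acetal exchange with methanol removes both MOM groups through oxocarbenium ions; the medium generates neither phenoxide nor enolate, so ring C should not open and C2 should keep its configuration, and the dilute acid and moderate temperature are meant to spare the prenyl alkene.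

**Compound list**
1 | 2,6-dimethoxytoluene | COc1cccc(OC)c1C | starting material
2 | 2-(3,5-dimethoxy-4-methylphenyl)-4,4,5,5-tetramethyl-1,3,2-dioxaborolane | COc1cc(B2OC(C)(C)C(C)(C)O2)cc(OC)c1C | intermediate
3 | 3,5-dimethoxy-4-methylphenol | COc1cc(O)cc(OC)c1C | intermediate
4 | ethyl propiolate | CCOC(=O)C#C | starting material
5 | ethyl (E)-3-(3,5-dimethoxy-4-methylphenoxy)acrylate | CCOC(=O)/C=C/Oc1cc(OC)c(C)c(OC)c1 | intermediate
6 | (E)-3-(3,5-dimethoxy-4-methylphenoxy)acrylic acid | COc1cc(O/C=C/C(=O)O)cc(OC)c1C | intermediate
7 | 5,7-dimethoxy-6-methylchromone | COc1cc2occc(=O)c2c(OC)c1C | intermediate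
8 | 5,7-dihydroxy-6-methylchromone | Cc1c(O)cc2occc(=O)c2c1O | intermediate
9 | 5-hydroxy-7-(methoxymethoxy)-6-methylchromone | COCOc1cc2occc(=O)c2c(O)c1C | intermediate
10 | prenyl bromide (1-bromo-3-methylbut-2-ene) | CC(C)=CCBr | starting material
11 | 7-(methoxymethoxy)-6-methyl-5-(prenyloxy)chromone | COCOc1cc2occc(=O)c2c(OCC=C(C)C)c1C | intermediate
12 | 7-(methoxymethoxy)-6-methyl-6-(2-methylbut-3-en-2-yl)-6H-chromene-4,5-dione (C6 ortho-dienone, racemic, formed in the flask) | O=C1C2=C(OC=CC2=O)C=C(OCOC)C1(C)C(C)(C)C=C | intermediate
13 | 7-(methoxymethoxy)-6-methyl-8-(3-methylbut-2-enyl)-8H-chromene-4,5-dione (C8 para-dienone, racemic, formed in the flask) | O=C1C2=C(OC=CC2=O)C(CC=C(C)C)C(OCOC)=C1C | intermediate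
14 | 5-hydroxy-7-(methoxymethoxy)-6-methyl-8-prenylchromone | COCOc1c(C)c(O)c2c(=O)ccoc2c1CC=C(C)C | intermediate
15 | 5,7-bis(methoxymethoxy)-6-methyl-8-prenylchromone | COCOc1c(C)c(OCOC)c2c(=O)ccoc2c1CC=C(C)C | intermediate
16 | 4-methoxyphenylboronic acid | COc1ccc(B(O)O)cc1 | starting material
17 | (2S)-5,7-bis(methoxymethoxy)-4′-methoxy-6-methyl-8-prenylflavanone | COc1ccc([C@@H]2CC(=O)c3c(OCOC)c(C)c(OCOC)c(CC=C(C)C)c3O2)cc1 | intermediate
18 | (2S)-5,7-dihydroxy-4′-methoxy-6-methyl-8-prenylflavanone | COc1ccc([C@@H]2CC(=O)c3c(O)c(C)c(O)c(CC=C(C)C)c3O2)cc1 | target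

**Step count**
Total: 12 steps. Longest linear sequence: 12 steps (1 → 18); 4, 10 and 16 enter as bought building blocks.

**Steps most likely to fail**

1. Step 11. Carbometalation at the donor-rich enone flanked by the 8-prenyl and 5-OMOM groups may be slow, so that protodeboronation of the boronic acid wins, or the catalyst may discriminate the two faces of C2 poorly. The fallback sets out from 15 and gives up catalytic face control for a racemic addition and a separation. Copper-mediated conjugate addition of (4-methoxyphenyl)magnesium bromide (CuBr·SMe2, TMSCl, THF, −78 → −20 °C) should give the racemic 4-(trimethylsilyloxy)-2H-chromene silyl enol ether F1. Brief treatment with aqueous citric acid in THF should hydrolyse it to the racemic flavanone F2. Preparative chromatography on a chiral stationary phase (amylose tris(3,5-dimethylphenylcarbamate)) would then separate the (2S)-enantiomer, which is 17, from the (2R)-enantiomer F3. The route is rejoined at 17.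

2. Step 9. The blocked C6 dienone may fragment with loss of the prenyl group instead of undergoing the Cope shift, or the Lewis acid may cleave the acetal during the long heating. The fallback sets out from 8 and installs the chain directly on carbon. Friedel–Crafts prenylation with 2-methylbut-3-en-2-ol and BF3·OEt2 in dioxane at room temperature can only occur at C8, the one free position of ring A, and should give 5,7-dihydroxy-6-methyl-8-prenylchromone F4. Double protection (NaH, MOMCl, 2.5 equiv each, DMF, 0 °C → rt) then returns to the route at 15, replacing steps 7 to 10.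

3. Step 5. The acid-labile aryl vinyl ether may be cleaved back to the phenol, or may oligomerise, before the E acid has isomerised and closed. The fallback sets out from 3 and builds ring C from a ketone instead. Ortho C-acetylation (Ac2O, BF3·OEt2, 80 °C, aqueous work-up; Fries-type) should give 1-(6-hydroxy-2,4-dimethoxy-3-methylphenyl)ethanone F5. Condensation with N,N-dimethylformamide dimethyl acetal (toluene, 100 °C) should give the enaminone (E)-3-(dimethylamino)-1-(6-hydroxy-2,4-dimethoxy-3-methylphenyl)prop-2-en-1-one F6. Cyclisation of the phenol onto the enaminone with loss of dimethylamine (aq HCl, CH2Cl2, 40 °C) returns to the route at 7.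

**Further compounds**
F1 | step 11 | racemic 2-(4-methoxyphenyl)-5,7-bis(methoxymethoxy)-6-methyl-8-prenyl-4-(trimethylsilyloxy)-2H-chromene | COc1ccc(C2C=C(O[Si](C)(C)C)c3c(OCOC)c(C)c(OCOC)c(CC=C(C)C)c3O2)cc1
F2 | step 11 | racemic 5,7-bis(methoxymethoxy)-4′-methoxy-6-methyl-8-prenylflavanone | COc1ccc(C2CC(=O)c3c(OCOC)c(C)c(OCOC)c(CC=C(C)C)c3O2)cc1
F3 | step 11 | (2R)-5,7-bis(methoxymethoxy)-4′-methoxy-6-methyl-8-prenylflavanone | COc1ccc([C@H]2CC(=O)c3c(OCOC)c(C)c(OCOC)c(CC=C(C)C)c3O2)cc1
F4 | step 9 | 5,7-dihydroxy-6-methyl-8-prenylchromone | Cc1c(O)c(CC=C(C)C)c2occc(=O)c2c1O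
F5 | step 5 | 1-(6-hydroxy-2,4-dimethoxy-3-methylphenyl)ethanone | CC(=O)c1c(O)cc(OC)c(C)c1OC
F6 | step 5 | (E)-3-(dimethylamino)-1-(6-hydroxy-2,4-dimethoxy-3-methylphenyl)prop-2-en-1-one | CN(C)/C=C/C(=O)c1c(O)cc(OC)c(C)c1OC
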